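A flask this slow is best followed by the fraction of D left, not by what has been made. J starts chains whose living ends E carry D into X, D also goes by itself to Q, G can end E as Z, and J may be lost to L.

| flask | D | G | J | remark | time |
|---|---|---|---|---|---|
| summer | 0.20 M | 0.060 M | 0.25 mol% | run made earlier |  |
| dusk | 0.20 M | 0.060 M | 0.55 mol% | run made earlier |  |
| noon | 0.30 M | 0.060 M | 0.37 mol% | run made earlier |  |
| flask | 0.20 M | 0.0600 M | 0.37 mol% |  | 50 min |

| run | time / min | X / % | D / % |
|---|---|---|---|
| summer | 4.00 | 1.9 | 94.1 |
| summer | 6.00 | 3.7 | 90.6 |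
| summer | 12.0 | 6.8 | 82.7 |
| summer | 20.0 | 9.8 | 73.8 |
| summer | 30.0 | 12.5 | 65.3 |
| summer | 50.0 | 14.0 | 52.3 |
| dusk | 4.00 | 4.6 | 91.5 |
| dusk | 6.00 | 7.7 | 86.7 |
| dusk | 12.0 | 14.7 | 75.8 |
| dusk | 20.0 | 20.5 | 64.1 |
| dusk | 30.0 | 24.7 | 54.5 |
| dusk | 50.0 | 28.0 | 42.4 |
| noon | 10.0 | 13.4 | 78.3 |
| noon | 20.0 | 21.3 | 64.3 |
| noon | 30.0 | 24.7 | 54.4 |
| noon | 40.0 | 27.0 | 47.0 |
| noon | 50.0 | 28.8 | 42.0 |

(standard deviation of a reading: 0.3 percentage points)

- the average divides the monomer in chains by the number of chains begun, living and dead together
- what was read earlier has a scatter of 0.3 percentage points, one standard deviation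
- candidate steps: D + J -> L; D + E -> X + E; D + J -> E + X; D -> Q; E + G -> Z
- the earlier runs do not show the number of chains; that part of a forecast is a guess

* average number of monomer units in a chain (chains begun, living or dead) at 50 min
* part of the D that has reacted at 50 min

Each road takes a share of the D present, so fractions left multiply and their logarithms add. Summer and dusk differ in J, so the ratio of D left at 50.0 min, 52.3% against 42.4%, belongs to the chains. Its logarithm, divided by the difference in J in moles per litre, gives 350 M⁻¹, the chain exponent: the drop in the logarithm of the fraction of D left, per mole of J charged per litre, at this G and time. Noon, not used for this, reckons to 42.3% and read 42.0%.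

In my reckoning for this flask, growth by itself, pseudo-first-order in D at a given level of E, leaves 77.2% of the D, which puts the reacted part at 22.8%. The loss to Q comes next: the summer reading with its chains divided out leaves 62.3% of the D on that road, and the two fractions multiplied give 48.1% left, a reckoned 51.9% reacted. The rest, the ending of chains and any J lost to L, already lies inside the exponent for D, but the runs show no chain count. X taken between the summer and dusk readings is 19.6%, and if every J began a chain, my reckoning gives an average chain of 53.0.

The forecast says 52% reacted and an average chain of 65, longer than my figure, and adds: “Efficiency is a guess”.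

The flask gives 52.0% reacted and an average chain of 61.0.

D + J → L (k = 0.307 M⁻¹ min⁻¹); D + E → X + E, rate k2*[E]*[D] (k = 21.4 M⁻¹ min⁻¹); D + J → E + X (k = 2.32 M⁻¹ min⁻¹); D → Q (k = 0.00942 min⁻¹); E + G → Z (k = 0.815 M⁻¹ min⁻¹) The exponent carried from summer to the neighbour with 0.93 mol% of J reckons 32.5% of D left, and that neighbour holds 32%. This flask is not at rest at 50 min, though J stands at 0%. By 500 min X goes from 19.9% to 21.1% and the average chain to 64.5, while Q climbs from 32.0% to 78.2% and D falls to 0.673%.

The readings stem from a simulated flask with constants of no real substance.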